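## Retrosynthetic overview

Core numbering: C1 = bridgehead next to CMe2 (C8); C5 = other bridgehead; C9 = bridging ketone; C2–C3(aroyl)–C4 = enolised β-diketone bridge; C6H2–C7H(prenyl)–C8Me2 = carbon bridge; ring A = C1–C2–C3–C4–C5–C9, ring B = C1–C8–C7–C6–C5–C9.
Enabling feature: ring A is a 2-aroylcyclohexane-1,3,5-trione, a folded tetraketide in which C9 and C4 are the two carbonyls of a malonyl unit on C5, and C1 and C3 are the γ- and α-carbons of an aryl 1,3-diketone; C1 and C5 are already linked through C6–C7–C8.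
Key disconnection: C1–C9 (closes ring B), followed in the same flask by C3–C4 (closes ring A); this opens both carbonyl bridges and both bridgehead stereocentres at once and leaves the acyclic diketone–malonate 20 with C7 as its only fixed stereocentre.
Precursor 20: C2–C3 by acylation of an aryl methyl ketone, C5–C6 by malonate alkylation, the C1 and C5 geranyl groups by enolate alkylations, C7 by Evans prenylation of a 3,3-dimethylglutarate half-ester.
Ring order: ring B, then ring A (one operation, step 12); the last step is desilylation of the catechol.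

Key step: step 12

Assumption: the carbon that becomes C1 is carried from 10 to 20 as a mixture of epimers (no descriptor in the SMILES), because step 12 turns it into a planar carbanion; the target is treated as the enol tautomer drawn.

## Route

Step 1
Reactants: 1 3,3-dimethylglutaric anhydride
Product: 2 5-tert-butoxy-3,3-dimethyl-5-oxopentanoic acid
Conditions: t-BuOH, DMAP (0.2 equiv), Et3N, PhMe, 80 °C
Reagents that add atoms: tert-butanol, CC(C)(C)O
Why: DMAP-catalysed alcoholysis of the symmetrical cyclic anhydride gives the mono-tert-butyl ester and so differentiates the two carboxyl termini (future C2 as ester, future C6 as acid) without forming a stereocentre.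

Step 2
Reactants: 2 5-tert-butoxy-3,3-dimethyl-5-oxopentanoic acid; 3 (4S)-4-benzyl-1,3-oxazolidin-2-one
Product: 5 tert-butyl 5-[(4S)-4-benzyl-2-oxo-1,3-oxazolidin-3-yl]-3,3-dimethyl-5-oxopentanoate, via mixed pivalic anhydride 4 (not isolated)
Conditions: PivCl, Et3N, THF, −20 °C; then 3, LiCl, −20 °C → rt
Reagents that add atoms: none
Why: Evans N-acylation through the mixed anhydride, in which the LiCl-activated oxazolidinone attacks the less hindered carbonyl, places the auxiliary next to the future C7.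

Step 3
Reactants: 5 tert-butyl 5-[(4S)-4-benzyl-2-oxo-1,3-oxazolidin-3-yl]-3,3-dimethyl-5-oxopentanoate; 6 prenyl bromide
Product: 7 tert-butyl (4S)-4-{[(4S)-4-benzyl-2-oxo-1,3-oxazolidin-3-yl]carbonyl}-3,3,7-trimethyloct-6-enoate
Conditions: NaN(SiMe3)2, THF, −78 °C; then 6, −78 → −30 °C
Reagents that add atoms: none
Why: Evans asymmetric alkylation, in which the chelated Z sodium enolate of the imide (far more acidic than the tert-butyl ester) is alkylated by the allylic bromide on the face opposite the benzyl group, sets C7, the only stereocentre carried into the key step.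

Step 4
Reactants: 7 tert-butyl (4S)-4-{[(4S)-4-benzyl-2-oxo-1,3-oxazolidin-3-yl]carbonyl}-3,3,7-trimethyloct-6-enoate
Product: 8 tert-butyl (4S)-4-(hydroxymethyl)-3,3,7-trimethyloct-6-enoate
Conditions: NaBH4, THF/H2O (4:1), 0 °C → rt
Reagents that add atoms: none
Why: Borohydride reduction of the N-acyloxazolidinone (reductive auxiliary cleavage) gives the primary alcohol at the future C6 without touching the tert-butyl ester or the alkene and without epimerising C7.

Step 5
Reactants: 8 tert-butyl (4S)-4-(hydroxymethyl)-3,3,7-trimethyloct-6-enoate; 9 geranyl bromide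
Product: 10 tert-butyl (4S)-2-[(2E)-3,7-dimethylocta-2,6-dien-1-yl]-4-(hydroxymethyl)-3,3,7-trimethyloct-6-enoate (both C2 epimers)
Conditions: LiN(i-Pr)2 (2.2 equiv), THF, −78 °C; then 9, DMPU, −78 → −40 °C
Reagents that add atoms: none
Why: In the alkoxide–ester-enolate dianion the lithium enolate is C-alkylated by the allylic bromide (SN2) much faster than the hindered alkoxide is O-alkylated, which installs the C1 geranyl group as an epimer mixture that step 12 erases.

Step 6
Reactants: 10 tert-butyl (4S)-2-[(2E)-3,7-dimethylocta-2,6-dien-1-yl]-4-(hydroxymethyl)-3,3,7-trimethyloct-6-enoate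
Product: 11 tert-butyl (4S)-2-[(2E)-3,7-dimethylocta-2,6-dien-1-yl]-4-(iodomethyl)-3,3,7-trimethyloct-6-enoate (both C2 epimers)
Conditions: I2, PPh3, imidazole, CH2Cl2, 0 °C → rt
Reagents that add atoms: iodine, [I][I]
Why: Appel iodination converts the primary alcohol into the iodide under neutral conditions that spare the trisubstituted alkenes and the tert-butyl ester and do not involve C7.

Step 7
Reactants: 11 tert-butyl (4S)-2-[(2E)-3,7-dimethylocta-2,6-dien-1-yl]-4-(iodomethyl)-3,3,7-trimethyloct-6-enoate; 12 dimethyl malonate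
Product: 13 dimethyl 2-[(2R,6E)-4-(tert-butoxycarbonyl)-3,3,7,11-tetramethyl-2-(3-methylbut-2-en-1-yl)dodeca-6,10-dien-1-yl]malonate (both C4 epimers of the side chain)
Conditions: NaH, 12 (3 equiv), DMF, 0 °C; then 11, 70 °C
Reagents that add atoms: none
Why: SN2 alkylation of sodium dimethyl malonate (malonic ester synthesis) by the primary iodide forms the C5–C6 bond, the excess of a small soft nucleophile in a polar aprotic solvent offsetting the β-branching.

Step 8
Reactants: 13 dimethyl 2-[(2R,6E)-4-(tert-butoxycarbonyl)-3,3,7,11-tetramethyl-2-(3-methylbut-2-en-1-yl)dodeca-6,10-dien-1-yl]malonate; 9 geranyl bromide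
Product: 14 dimethyl 2-[(2E)-3,7-dimethylocta-2,6-dien-1-yl]-2-[(2R,6E)-4-(tert-butoxycarbonyl)-3,3,7,11-tetramethyl-2-(3-methylbut-2-en-1-yl)dodeca-6,10-dien-1-yl]malonate
Conditions: NaH, THF/DMF, 0 °C; then 9, rt
Reagents that add atoms: none
Why: A second malonate alkylation with the reactive allylic bromide makes C5 quaternary (still prochiral), which removes the acidic malonate hydrogen so that both ester groups stay electrophilic in step 12.

Step 9
Reactants: 14 dimethyl 2-[(2E)-3,7-dimethylocta-2,6-dien-1-yl]-2-[(2R,6E)-4-(tert-butoxycarbonyl)-3,3,7,11-tetramethyl-2-(3-methylbut-2-en-1-yl)dodeca-6,10-dien-1-yl]malonate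
Product: 16 dimethyl 2-[(2R,6E)-4-carboxy-3,3,7,11-tetramethyl-2-(3-methylbut-2-en-1-yl)dodeca-6,10-dien-1-yl]-2-[(2E)-3,7-dimethylocta-2,6-dien-1-yl]malonate, via trimethylsilyl ester 15 (not isolated)
Conditions: TMSOTf, 2,6-lutidine, CH2Cl2, 0 °C; then H2O, THF, pH 5 buffer
Reagents that add atoms: none
Why: Silyl-triflate-mediated tert-butyl ester cleavage (loss of 2-methylpropene from the O-silylated ester, buffered by 2,6-lutidine) frees the C2 carboxylic acid without protic acid, so the trisubstituted alkenes and the methyl esters should survive.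

Step 10
Reactants: 17 1-(3,4-dihydroxyphenyl)ethanone
Product: 18 1-[3,4-bis(tert-butyldimethylsilyloxy)phenyl]ethanone
Conditions: TBSCl (2.4 equiv), imidazole, DMF, rt
Reagents that add atoms: tert-butyldimethylsilyl chloride, CC(C)(C)[Si](C)(C)Cl
Why: Imidazole-mediated silylation of both phenols gives a catechol protection that tolerates amide bases and is removed by fluoride.

Step 11
Reactants: 16 dimethyl 2-[(2R,6E)-4-carboxy-3,3,7,11-tetramethyl-2-(3-methylbut-2-en-1-yl)dodeca-6,10-dien-1-yl]-2-[(2E)-3,7-dimethylocta-2,6-dien-1-yl]malonate; 18 1-[3,4-bis(tert-butyldimethylsilyloxy)phenyl]ethanone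
Product: 20 dimethyl 2-[(2R,6E)-4-{3-[3,4-bis(tert-butyldimethylsilyloxy)phenyl]-3-oxopropanoyl}-3,3,7,11-tetramethyl-2-(3-methylbut-2-en-1-yl)dodeca-6,10-dien-1-yl]-2-[(2E)-3,7-dimethylocta-2,6-dien-1-yl]malonate, via acid chloride 19 (not isolated)
Conditions: Me2C=C(Cl)NMe2, CH2Cl2, 0 °C → rt; then 18 (2 equiv), MgBr2·OEt2, i-Pr2NEt, CH2Cl2, 0 °C → rt
Reagents that add atoms: none
Why: Neutral acid chloride formation (Ghosez reagent) followed by Claisen-type C-acylation of the aryl methyl ketone under soft enolisation forms the C2–C3 bond and gives the 1,3-diketone without a strong base that could start the cyclisation early.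

Step 12
Reactants: 20 dimethyl 2-[(2R,6E)-4-{3-[3,4-bis(tert-butyldimethylsilyloxy)phenyl]-3-oxopropanoyl}-3,3,7,11-tetramethyl-2-(3-methylbut-2-en-1-yl)dodeca-6,10-dien-1-yl]-2-[(2E)-3,7-dimethylocta-2,6-dien-1-yl]malonate
Product: 22 (1S,5S,7R)-3-[3,4-bis(tert-butyldimethylsilyloxy)benzoyl]-1,5-bis[(2E)-3,7-dimethylocta-2,6-dien-1-yl]-4-hydroxy-8,8-dimethyl-7-(3-methylbut-2-en-1-yl)bicyclo[3.3.1]non-3-ene-2,9-dione, via monocyclic triketo ester 21 (not isolated)
Conditions: LiN(i-Pr)2 (3.2 equiv), THF (0.01 M), −78 → 0 °C, then 40 °C; aq. NH4Cl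
Reagents that add atoms: none
Why: Proposed new method: LiN(i-Pr)2 converts 20 first into the C3 diketonate and then, by removing the only remaining acidic hydrogen (C1–H; the aryl ketone has no α-hydrogen and C5 is quaternary), into the 1,3-diketone dianion, whose γ-carbon C1 attacks one ester group of the C5 malonate to form the C1–C9 bond and ring B (21), after which the diketonate carbon C3 of 21 attacks the second ester (C4) to close ring A and give the triketonate of 22, the thermodynamic sink. The closest known reactions are the Hauser–Harris γ-acylation of β-diketone dianions with esters and the Claisen cyclisation of 3,5,7-triketo esters to acylphloroglucinols; their tandem intramolecular use at a methine γ-carbon to build both rings of a bicyclo[3.3.1]nonane is new. Ring B closes in the 6-(enolexo)-exo-trig mode and ring A in the 6-(enolendo)-exo-trig mode. C7 is the only stereocentre of 20 and controls both new ones: in the chair transition state of the first closure the C7 prenyl group and the two geranyl groups should take equatorial sites, so the diketonate arm on C1 and the spectator ester on C5 are axial and syn, held by a bridging lithium ion, which fixes C1 and C5 together by choosing one face of the dianion and one of the two diastereotopic ester groups. The step needs γ- over α-acylation (secured by the dianion), C- over O-acylation in the second closure (the enol lactone from O-acylation is itself an acyl donor and is funnelled to the triketonate) and the syn-diaxial isomer of 21 (only this isomer can bridge, so a mis-set isomer stays monocyclic and is separated).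

Step 13
Reactants: 22 (1S,5S,7R)-3-[3,4-bis(tert-butyldimethylsilyloxy)benzoyl]-1,5-bis[(2E)-3,7-dimethylocta-2,6-dien-1-yl]-4-hydroxy-8,8-dimethyl-7-(3-methylbut-2-en-1-yl)bicyclo[3.3.1]non-3-ene-2,9-dione
Product: 23 (1S,5S,7R)-3-(3,4-dihydroxybenzoyl)-1,5-bis[(2E)-3,7-dimethylocta-2,6-dien-1-yl]-4-hydroxy-8,8-dimethyl-7-(3-methylbut-2-en-1-yl)bicyclo[3.3.1]non-3-ene-2,9-dione (CNP0178719.1)
Conditions: n-Bu4NF, AcOH, THF, 0 °C → rt
Reagents that add atoms: none
Why: Fluoride-mediated cleavage of the two aryl silyl ethers, buffered with acetic acid so that the acidic triketone and the catechol do not meet strong base, should release the target without touching its stereocentres.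

## Compound list

1 | 3,3-dimethylglutaric anhydride (4,4-dimethyloxane-2,6-dione) | CC1(C)CC(=O)OC(=O)C1 | starting material
2 | 5-tert-butoxy-3,3-dimethyl-5-oxopentanoic acid (mono-tert-butyl 3,3-dimethylglutarate) | CC(C)(C)OC(=O)CC(C)(C)CC(=O)O | intermediate
3 | (4S)-4-benzyl-1,3-oxazolidin-2-one | O=C1N[C@@H](Cc2ccccc2)CO1 | starting material
4 | mixed anhydride of 2 with pivalic acid (not isolated) | CC(C)(C)OC(=O)CC(C)(C)CC(=O)OC(=O)C(C)(C)C | intermediate
5 | tert-butyl 5-[(4S)-4-benzyl-2-oxo-1,3-oxazolidin-3-yl]-3,3-dimethyl-5-oxopentanoate | CC(C)(C)OC(=O)CC(C)(C)CC(=O)N1[C@@H](Cc2ccccc2)COC1=O | intermediate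
6 | prenyl bromide (1-bromo-3-methylbut-2-ene) | CC(C)=CCBr | starting material
7 | tert-butyl (4S)-4-{[(4S)-4-benzyl-2-oxo-1,3-oxazolidin-3-yl]carbonyl}-3,3,7-trimethyloct-6-enoate | CC(C)(C)OC(=O)CC(C)(C)[C@H](CC=C(C)C)C(=O)N1[C@@H](Cc2ccccc2)COC1=O | intermediate
8 | tert-butyl (4S)-4-(hydroxymethyl)-3,3,7-trimethyloct-6-enoate | CC(C)(C)OC(=O)CC(C)(C)[C@H](CC=C(C)C)CO | intermediate
9 | geranyl bromide ((2E)-1-bromo-3,7-dimethylocta-2,6-diene) | CC(C)=CCC/C(C)=C/CBr | starting material
10 | tert-butyl (4S)-2-[(2E)-3,7-dimethylocta-2,6-dien-1-yl]-4-(hydroxymethyl)-3,3,7-trimethyloct-6-enoate (both C2 epimers) | CC(C)(C)OC(=O)C(C/C=C(\C)CCC=C(C)C)C(C)(C)[C@H](CC=C(C)C)CO | intermediate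
11 | tert-butyl (4S)-2-[(2E)-3,7-dimethylocta-2,6-dien-1-yl]-4-(iodomethyl)-3,3,7-trimethyloct-6-enoate (both C2 epimers) | CC(C)(C)OC(=O)C(C/C=C(\C)CCC=C(C)C)C(C)(C)[C@H](CC=C(C)C)CI | intermediate
12 | dimethyl malonate | COC(=O)CC(=O)OC | starting material
13 | dimethyl 2-[(2R,6E)-4-(tert-butoxycarbonyl)-3,3,7,11-tetramethyl-2-(3-methylbut-2-en-1-yl)dodeca-6,10-dien-1-yl]malonate (both C4 epimers of the side chain) | COC(=O)C(C[C@@H](CC=C(C)C)C(C)(C)C(C/C=C(\C)CCC=C(C)C)C(=O)OC(C)(C)C)C(=O)OC | intermediate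
14 | dimethyl 2-[(2E)-3,7-dimethylocta-2,6-dien-1-yl]-2-[(2R,6E)-4-(tert-butoxycarbonyl)-3,3,7,11-tetramethyl-2-(3-methylbut-2-en-1-yl)dodeca-6,10-dien-1-yl]malonate | COC(=O)C(C/C=C(\C)CCC=C(C)C)(C[C@@H](CC=C(C)C)C(C)(C)C(C/C=C(\C)CCC=C(C)C)C(=O)OC(C)(C)C)C(=O)OC | intermediate
15 | trimethylsilyl ester of acid 16 (not isolated) | COC(=O)C(C/C=C(\C)CCC=C(C)C)(C[C@@H](CC=C(C)C)C(C)(C)C(C/C=C(\C)CCC=C(C)C)C(=O)O[Si](C)(C)C)C(=O)OC | intermediate
16 | dimethyl 2-[(2R,6E)-4-carboxy-3,3,7,11-tetramethyl-2-(3-methylbut-2-en-1-yl)dodeca-6,10-dien-1-yl]-2-[(2E)-3,7-dimethylocta-2,6-dien-1-yl]malonate | COC(=O)C(C/C=C(\C)CCC=C(C)C)(C[C@@H](CC=C(C)C)C(C)(C)C(C/C=C(\C)CCC=C(C)C)C(=O)O)C(=O)OC | intermediate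
17 | 1-(3,4-dihydroxyphenyl)ethanone (3',4'-dihydroxyacetophenone) | CC(=O)c1ccc(O)c(O)c1 | starting material
18 | 1-[3,4-bis(tert-butyldimethylsilyloxy)phenyl]ethanone | CC(=O)c1ccc(O[Si](C)(C)C(C)(C)C)c(O[Si](C)(C)C(C)(C)C)c1 | intermediate
19 | acid chloride of 16 (not isolated) | COC(=O)C(C/C=C(\C)CCC=C(C)C)(C[C@@H](CC=C(C)C)C(C)(C)C(C/C=C(\C)CCC=C(C)C)C(=O)Cl)C(=O)OC | intermediate
20 | dimethyl 2-[(2R,6E)-4-{3-[3,4-bis(tert-butyldimethylsilyloxy)phenyl]-3-oxopropanoyl}-3,3,7,11-tetramethyl-2-(3-methylbut-2-en-1-yl)dodeca-6,10-dien-1-yl]-2-[(2E)-3,7-dimethylocta-2,6-dien-1-yl]malonate (both epimers at the diketone-bearing carbon) | COC(=O)C(C/C=C(\C)CCC=C(C)C)(C[C@@H](CC=C(C)C)C(C)(C)C(C/C=C(\C)CCC=C(C)C)C(=O)CC(=O)c1ccc(O[Si](C)(C)C(C)(C)C)c(O[Si](C)(C)C(C)(C)C)c1)C(=O)OC | intermediate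
21 | methyl 3-{3-[3,4-bis(tert-butyldimethylsilyloxy)phenyl]-3-oxopropanoyl}-1,3-digeranyl-4,4-dimethyl-5-prenyl-2-oxocyclohexane-1-carboxylate, ester and diketone arm cis to each other and trans to the prenyl group (not isolated) | CC(C)=CCC/C(C)=C/C[C@@]1(C(=O)OC)C[C@@H](CC=C(C)C)C(C)(C)[C@](C/C=C(\C)CCC=C(C)C)(C(=O)CC(=O)c2ccc(O[Si](C)(C)C(C)(C)C)c(O[Si](C)(C)C(C)(C)C)c2)C1=O | intermediate
22 | (1S,5S,7R)-3-[3,4-bis(tert-butyldimethylsilyloxy)benzoyl]-1,5-bis[(2E)-3,7-dimethylocta-2,6-dien-1-yl]-4-hydroxy-8,8-dimethyl-7-(3-methylbut-2-en-1-yl)bicyclo[3.3.1]non-3-ene-2,9-dione | CC(C)=CCC/C(C)=C/C[C@]12C[C@@H](CC=C(C)C)C(C)(C)[C@](C/C=C(\C)CCC=C(C)C)(C(=O)C(C(=O)c3ccc(O[Si](C)(C)C(C)(C)C)c(O[Si](C)(C)C(C)(C)C)c3)=C1O)C2=O | intermediate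
23 | (1S,5S,7R)-3-(3,4-dihydroxybenzoyl)-1,5-bis[(2E)-3,7-dimethylocta-2,6-dien-1-yl]-4-hydroxy-8,8-dimethyl-7-(3-methylbut-2-en-1-yl)bicyclo[3.3.1]non-3-ene-2,9-dione (CNP0178719.1; C7 prenyl exo, trans to the C2–C4 bridge) | CC(C)=CCC/C(C)=C/C[C@]12C[C@@H](CC=C(C)C)C(C)(C)[C@](C/C=C(\C)CCC=C(C)C)(C(=O)C(C(=O)c3ccc(O)c(O)c3)=C1O)C2=O | target

## Step count and risks

Total step count: 13. Longest linear sequence: 12 steps (steps 1–9 and 11–13; step 10 is a one-step side branch).

**Step 12 (Proposed new method).** What may go wrong: incomplete deprotonation of the hindered C1 methine, slow bond formation between two fully substituted carbons so that the dianion is quenched or cleaved, and poor selection between the two diastereotopic ester groups. The fallback uses known chemistry, sets out from 8 and returns at 21, then at 22. It leaves the C1 geranyl group out until ring B exists, so that the C1–C9 bond is made by an ordinary enolate-driven Claisen condensation at a methylene carbon. Alcohol 8 is converted (I2, PPh3, imidazole) into the iodide F1, which alkylates NaCH(CO2Me)2 to give the triester F2. NaH and 9 give the quaternary malonate F3, ZnBr2 in CH2Cl2 frees the acid F4, and the acid chloride F5 (Ghosez reagent) reacts with Me2CuLi to give the methyl ketone F6. NaOMe in MeOH closes ring B to the 2-acetylcyclohexanone F7, which forms a stable enolate. K2CO3 and 9 in acetone should C-geranylate C1 to the diketo ester F8, with the acetyl group cis to the ester. The lithium enolate of the acetyl group (LiN(i-Pr)2, −78 °C) adds to the silylated aldehyde F9 (from commercial 3,4-dihydroxybenzaldehyde, TBSCl, imidazole) to give the aldol F10, and Dess–Martin oxidation gives 21. LiN(SiMe3)2 in THF then effects the known Claisen cyclisation of the triketo ester to 22.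

**Step 7.** What may go wrong: slow bimolecular substitution at the β-branched C6, so that elimination or lactonisation by the neighbouring ester takes over. The fallback sets out from 10 and returns at 14, and forms the C5–C6 bond by condensation instead of substitution. Dess–Martin oxidation of 10 gives the aldehyde F11. Knoevenagel condensation with 12 (TiCl4, pyridine, THF, 0 °C) gives the alkylidene malonate F12. Conjugate reduction with LiBH(s-Bu)3 at −78 °C and alkylation of the resulting malonate enolate with 9 gives 14 directly.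

**Step 3.** What may go wrong: sluggish alkylation of the enolate next to the quaternary carbon, with enolate breakdown on warming and low conversion. The fallback sets out from 5 and returns at 7, and builds the prenyl group in two stages. The sodium enolate of 5 is alkylated with the smaller and more reactive allyl iodide to give the allyl imide F13. Cross-metathesis with 2-methylbut-2-ene (second-generation Grubbs catalyst) then completes the prenyl group of 7.

## Further compounds

F1 | step 12 | tert-butyl (4S)-4-(iodomethyl)-3,3,7-trimethyloct-6-enoate | CC(C)(C)OC(=O)CC(C)(C)[C@H](CC=C(C)C)CI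
F2 | step 12 | dimethyl 2-[(2R)-4-(tert-butoxycarbonyl)-3,3-dimethyl-2-(3-methylbut-2-en-1-yl)butyl]malonate | COC(=O)C(C[C@@H](CC=C(C)C)C(C)(C)CC(=O)OC(C)(C)C)C(=O)OC
F3 | step 12 | dimethyl 2-[(2R)-4-(tert-butoxycarbonyl)-3,3-dimethyl-2-(3-methylbut-2-en-1-yl)butyl]-2-[(2E)-3,7-dimethylocta-2,6-dien-1-yl]malonate | COC(=O)C(C/C=C(\C)CCC=C(C)C)(C[C@@H](CC=C(C)C)C(C)(C)CC(=O)OC(C)(C)C)C(=O)OC
F4 | step 12 | (4R)-6,6-bis(methoxycarbonyl)-3,3,9,13-tetramethyl-4-(3-methylbut-2-en-1-yl)tetradeca-8,12-dienoic acid | COC(=O)C(C/C=C(\C)CCC=C(C)C)(C[C@@H](CC=C(C)C)C(C)(C)CC(=O)O)C(=O)OC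
F5 | step 12 | acid chloride of F4 | COC(=O)C(C/C=C(\C)CCC=C(C)C)(C[C@@H](CC=C(C)C)C(C)(C)CC(=O)Cl)C(=O)OC
F6 | step 12 | dimethyl 2-[(2R)-3,3-dimethyl-2-(3-methylbut-2-en-1-yl)-5-oxohexyl]-2-[(2E)-3,7-dimethylocta-2,6-dien-1-yl]malonate | COC(=O)C(C/C=C(\C)CCC=C(C)C)(C[C@@H](CC=C(C)C)C(C)(C)CC(C)=O)C(=O)OC
F7 | step 12 | methyl 3-acetyl-1-geranyl-4,4-dimethyl-5-prenyl-2-oxocyclohexane-1-carboxylate, ester trans to the prenyl group, C3 enolisable | CC(C)=CCC/C(C)=C/C[C@@]1(C(=O)OC)C[C@@H](CC=C(C)C)C(C)(C)C(C(C)=O)C1=O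
F8 | step 12 | methyl 3-acetyl-1,3-digeranyl-4,4-dimethyl-5-prenyl-2-oxocyclohexane-1-carboxylate, acetyl cis to the ester and trans to the prenyl group | CC(C)=CCC/C(C)=C/C[C@@]1(C(=O)OC)C[C@@H](CC=C(C)C)C(C)(C)[C@](C/C=C(\C)CCC=C(C)C)(C(C)=O)C1=O
F9 | step 12 | 3,4-bis(tert-butyldimethylsilyloxy)benzaldehyde | O=Cc1ccc(O[Si](C)(C)C(C)(C)C)c(O[Si](C)(C)C(C)(C)C)c1
F10 | step 12 | aldol adduct of F8 and F9 (β-hydroxy ketone, both carbinol epimers) | CC(C)=CCC/C(C)=C/C[C@@]1(C(=O)OC)C[C@@H](CC=C(C)C)C(C)(C)[C@](C/C=C(\C)CCC=C(C)C)(C(=O)CC(O)c2ccc(O[Si](C)(C)C(C)(C)C)c(O[Si](C)(C)C(C)(C)C)c2)C1=O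
F11 | step 7 | tert-butyl (4S)-2-[(2E)-3,7-dimethylocta-2,6-dien-1-yl]-4-formyl-3,3,7-trimethyloct-6-enoate (both C2 epimers) | CC(C)(C)OC(=O)C(C/C=C(\C)CCC=C(C)C)C(C)(C)[C@H](CC=C(C)C)C=O
F12 | step 7 | dimethyl 2-[(2R,6E)-4-(tert-butoxycarbonyl)-3,3,7,11-tetramethyl-2-(3-methylbut-2-en-1-yl)dodeca-6,10-dien-1-ylidene]malonate | COC(=O)C(=C[C@@H](CC=C(C)C)C(C)(C)C(C/C=C(\C)CCC=C(C)C)C(=O)OC(C)(C)C)C(=O)OC
F13 | step 3 | tert-butyl (4S)-4-{[(4S)-4-benzyl-2-oxo-1,3-oxazolidin-3-yl]carbonyl}-3,3-dimethylhept-6-enoate | CC(C)(C)OC(=O)CC(C)(C)[C@H](CC=C)C(=O)N1[C@@H](Cc2ccccc2)COC1=O
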